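Late in a run the target is down to little: at 4.00 h maple shows 2%, ash 3% and alder 1%. The target is therefore a way station, and the books are kept on the starting material, the limiting reagent, charged below either nucleophile.

| flask | starting material | first nucleophile | second nucleophile | protic impurity | remark | time |
|---|---|---|---|---|---|---|
| maple | 20 mM | 100 mM | 22 mM | 5 mM | run made earlier |  |
| ash | 20 mM | 100 mM | 22 mM | 7.5 mM | run made earlier |  |
| alder | 20 mM | 200 mM | 22 mM | 10 mM | run made earlier |  |
| flask | 20 mM | 100 mM | 22.0 mM | 10.0 mM |  | 6.0 h |

| maple: time / h | maple: target / % | ash: time / h | ash: target / % | alder: time / h | alder: target / % |
|---|---|---|---|---|---|
| 0.0833 | 14 | 0.0833 | 15 | 0.0833 | 18 |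
| 0.333 | 25 | 0.333 | 21 | 0.333 | 26 |
| 1.00 | 12 | 1.00 | 13 | 1.00 | 18 |
| 4.00 | 2 | 4.00 | 3 | 4.00 | 1 |

(readings scatter by 1.5 percentage points)

- steps thought possible: second nucleophile + target -> over-reaction product; first nucleophile + intermediate -> target; second nucleophile + intermediate -> other capture product; starting material -> intermediate; first nucleophile + protic impurity -> quenched reagent

- the moment within 6.0 h at which there is most target
- the amount of target, in percent of the starting material charged, at that time
- earliest time at which at least nineteen twentieths of that best amount are there
- latest time at which they still are

The first entry is the protic impurity, reckoned to take first nucleophile one for one. The second is the fork: each mole of starting material becomes intermediate, and one nucleophile catches it. Dividing the rate into target by the rate into other capture product removes both time and the intermediate, leaving the capture odds, which are a selectivity factor times net first nucleophile over second nucleophile.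

Alder has twice the net first nucleophile of maple and the same second nucleophile. Taking conversion as equal at 0.0833 h, the readings there stand in the ratio 1.29, which is read as the ratio of target shares. A share is the odds over one plus the odds, so maple's odds read 1.25. That gives a selectivity factor of 0.289, a reading that carries the scatter.

Holding the charges through the whole run as an approximation, the flask has odds of 1.18. Its ledger books 54.2% of the starting material through target and 45.8% to other capture product. Either route costs one second nucleophile, so 9.09% of that charge remains when the books close. Scaling maple's peak reading by the target shares gives 24.4% near 0.333 h.

The forecast gives 23.5% at 0.35 h, less than the 24.4% reckoned here, with a window from 0.24 h to 0.49 h, and holds that "The impurity probably just removes its equivalent of first nucleophile".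

The flask peaks at 0.345 h with 23.2%, and the window asked for runs from 0.232 h to 0.496 h. At the peak, 21.2% is already over-reaction product. At 6.00 h the flask holds 41.1% as other capture product, against the 45.8% booked by the odds.

    second nucleophile + target → over-reaction product (k = 4.10 /M/min)
    first nucleophile + intermediate → target (k = 73.0 /M/min)
    second nucleophile + intermediate → other capture product (k = 300 /M/min)
    starting material → intermediate (k = 0.0770 /min)
    first nucleophile + protic impurity → quenched reagent (k = 7.60 /M/min)

With 170 mM of first nucleophile, the neighbour's odds come to 2.11, which books 32.2% to other capture product and a peak near 29.0%. Computed, that neighbour ends with 29.1% as other capture product and has a best of 27.3%.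

The runs were computed on assumed constants, noise included.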